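**Plan**

- Retrosynthesis: the C7–propenyl bond is cut first (Suzuki coupling on a C7 bromide). After a carboxyl group is put back on C2, the O1–C2 and C2–C3 bonds of the dioxane ring are cut, which removes C2 with its syringyl ring as an aryl(ester)carbene.
- Enabling feature: the six-membered ring O1–C2–C3–O4 fused to the arene is the one-carbon homologue of a five-membered catechol acetal. O1 and O4 are the catechol oxygens, C3 with its methyl group is the acetal carbon of a 2-methyl-1,3-benzodioxole, and C2 is the single aryl-bearing carbon inserted between O1 and C3.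
- Forward: the benzodioxole (2 steps) and the aryl diazoacetate (3 steps) are joined in one step, in which the dioxane ring arises by oxonium ylide formation at O1 and [1,2]-shift of the acetal carbon. The C2 ester is then removed, the propenyl group coupled on and the phenol freed.
- Stereochemistry: C3 (R) comes from the chiral bisoxazoline copper catalyst in the ring expansion. C2 (R) is set last, thermodynamically, by quinone-methide equilibration to the trans isomer. The E alkene comes from the boronic acid.

Key step: step 6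

Assumption: the bisoxazoline enantiomer used in step 6 is the one that gives the (3R) series.

**Route**

Step 1
Reactants: 1 5-bromo-2-hydroxy-3-methoxybenzaldehyde
Product: 3 5-bromo-3-methoxybenzene-1,2-diol, via aryl formate 2 (not isolated)
Conditions: 30 % aq. H2O2, NaOH, H2O/THF, 0 °C to rt, under N2; then HCl
Reagents that add atoms: hydrogen peroxide, OO
Why: Dakin oxidation, in which hydroperoxide adds to the aldehyde ortho to the phenoxide, the electron-rich aryl group migrates to oxygen and formate 2 is hydrolysed in the basic medium, should give the catechol.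

Step 2
Reactants: 3 5-bromo-3-methoxybenzene-1,2-diol; 4 acetaldehyde dimethyl acetal (1,1-dimethoxyethane)
Product: 5 rac-6-bromo-4-methoxy-2-methyl-1,3-benzodioxole
Conditions: TsOH·H2O (2 mol %), toluene, 90 °C, 4 Å MS to take up MeOH; Et3N quench
Reagents that add atoms: none
Why: Acid-catalysed transacetalisation driven by removal of methanol should close the five-membered ethylidene acetal on the catechol; the racemic acetal carbon is of no consequence because it is planarised in step 6.

Step 3
Reactants: 6 (4-hydroxy-3,5-dimethoxyphenyl)acetic acid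
Product: 7 methyl (4-hydroxy-3,5-dimethoxyphenyl)acetate
Conditions: MeOH, H2SO4 (cat.), reflux
Reagents that add atoms: methanol, CO
Why: Fischer esterification of an unhindered arylacetic acid in methanol as solvent, which leaves the phenol untouched.

Step 4
Reactants: 7 methyl (4-hydroxy-3,5-dimethoxyphenyl)acetate
Product: 8 methyl [3,5-dimethoxy-4-(pivaloyloxy)phenyl]acetate
Conditions: PivCl, Et3N, DMAP (cat.), CH2Cl2, 0 °C to rt
Reagents that add atoms: pivaloyl chloride, CC(C)(C)C(=O)Cl
Why: DMAP-catalysed O-acylation gives a pivalate that removes the carbene-trapping O–H bond, should withstand DBU, iodide and thiyl radicals, and is cleaved by mild methanolysis at the end.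

Step 5
Reactants: 8 methyl [3,5-dimethoxy-4-(pivaloyloxy)phenyl]acetate
Product: 9 methyl 2-diazo-2-[3,5-dimethoxy-4-(pivaloyloxy)phenyl]acetate
Conditions: 4-acetamidobenzenesulfonyl azide (p-ABSA), DBU, MeCN, 0 °C to rt
Reagents that add atoms: 4-acetamidobenzenesulfonyl azide, CC(=O)Nc1ccc(cc1)S(=O)(=O)N=[N+]=[N-]
Why: Regitz diazo transfer to the benzylic ester enolate is the standard entry to aryl diazoacetates.

Step 6
Reactants: 5 rac-6-bromo-4-methoxy-2-methyl-1,3-benzodioxole (3 equiv); 9 methyl 2-diazo-2-[3,5-dimethoxy-4-(pivaloyloxy)phenyl]acetate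
Product: 11 methyl (3R)-7-bromo-2-[3,5-dimethoxy-4-(pivaloyloxy)phenyl]-5-methoxy-3-methyl-2,3-dihydro-1,4-benzodioxine-2-carboxylate as both C2 epimers, via oxonium ylide 10 (not isolated)
Conditions: Cu(MeCN)4PF6 (5 mol %), 2,2'-(propane-2,2-diyl)bis(4-tert-butyl-4,5-dihydrooxazole) (6 mol %, one enantiomer of the required handedness), CH2Cl2, 4 Å MS, 30 °C, slow addition of 9
Reagents that add atoms: none
Why: Proposed new method: the chiral monovalent copper complex should expel N2 from 9 to give an electrophilic aryl(ester) copper carbene, which is captured by a lone pair of O1 of 5 (the oxygen on C7a, remote from the methoxy group) to give the copper-bound oxonium ylide 10; heterolysis of its weakened O1–acetal carbon bond leaves an oxocarbenium ion stabilised by the second catechol oxygen and tethered to a copper ester enolate, and C–C bond formation between the enolate carbon and the oxocarbenium carbon completes a formal [1,2]-Stevens shift that places the carbene carbon between O1 and the former acetal carbon. The closest known reaction type is the copper- or rhodium-carbene ring expansion of oxetanes to tetrahydrofurans and of 1,3-dioxolanes to 1,4-dioxanes through oxonium ylides, which has not been shown on a catechol acetal. The 1,4-dioxane ring closes by a 6-(enolexo)-endo-trig attack of the enolate on the oxocarbenium carbon, the two reacting ends being held on adjacent positions of the arene. The C3 stereocentre is set in this C–C bond formation by the bisoxazoline ligand on copper, which has to differentiate the two faces of the planar oxocarbenium ion so that both enantiomers of racemic 5 converge on the (3R) series, and the excess of 5 lets the catalyst also select between the acetal enantiomers should part of the shift proceed with retention; the configuration of the quaternary C2 is left open because that centre is planarised in step 8 and equilibrated in step 10. The step needs ylide formation at O1 and not at the other acetal oxygen, which is shielded by the neighbouring 4-methoxy group whereas O1 has only a ring hydrogen next to it. It also needs the carbene to spare the arene and the acetal C–H bond, which the bromine flanking both free ring positions, the low hydridic character of an acetal C–H bond and slow addition of 9 to an excess of 5 are meant to secure.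

Step 7
Reactants: 11 methyl (3R)-7-bromo-2-[3,5-dimethoxy-4-(pivaloyloxy)phenyl]-5-methoxy-3-methyl-2,3-dihydro-1,4-benzodioxine-2-carboxylate (both C2 epimers)
Product: 12 (3R)-7-bromo-2-[3,5-dimethoxy-4-(pivaloyloxy)phenyl]-5-methoxy-3-methyl-2,3-dihydro-1,4-benzodioxine-2-carboxylic acid as both C2 epimers
Conditions: LiI (5 equiv), pyridine, reflux; then 1 M HCl
Reagents that add atoms: none
Why: SN2 dealkylation of the methyl ester by iodide takes place at the methyl carbon, so it is indifferent to the congestion around the fully substituted C2 and should leave the aryl pivalate, which never meets hydroxide, in place.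

Step 8
Reactants: 12 (3R)-7-bromo-2-[3,5-dimethoxy-4-(pivaloyloxy)phenyl]-5-methoxy-3-methyl-2,3-dihydro-1,4-benzodioxine-2-carboxylic acid (both C2 epimers)
Product: 13 4-[(3R)-7-bromo-5-methoxy-3-methyl-2,3-dihydro-1,4-benzodioxin-2-yl]-2,6-dimethoxyphenyl pivalate as both C2 epimers
Conditions: 9-mesityl-10-phenylacridinium tetrafluoroborate (5 mol %), (PhS)2 (20 mol %), i-Pr2NEt (20 mol %), CF3CH2OH, 450 nm LEDs, rt
Reagents that add atoms: none
Why: Photoredox hydrodecarboxylation, in which the excited acridinium salt oxidises the carboxylate, CO2 is lost to give the benzylic alpha-oxy C2 radical and thiophenol delivers the hydrogen atom, should give the C2–H compound without touching C3; the high thiol load is meant to outrun beta-scission of the C3–O4 bond.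

Step 9
Reactants: 13 4-[(3R)-7-bromo-5-methoxy-3-methyl-2,3-dihydro-1,4-benzodioxin-2-yl]-2,6-dimethoxyphenyl pivalate (both C2 epimers); 14 (E)-prop-1-enylboronic acid
Product: 15 4-{(3R)-5-methoxy-3-methyl-7-[(E)-prop-1-enyl]-2,3-dihydro-1,4-benzodioxin-2-yl}-2,6-dimethoxyphenyl pivalate as both C2 epimers
Conditions: Pd(OAc)2 (3 mol %), SPhos (2-dicyclohexylphosphino-2',6'-dimethoxybiphenyl, 6 mol %), K3PO4 (3 equiv), toluene/H2O 10:1, 70 °C
Reagents that add atoms: none
Why: Suzuki–Miyaura coupling, in which the electron-rich biarylphosphine lets zerovalent palladium insert into the electron-rich aryl bromide and the alkenyl group is transferred with retention of the E geometry; with the phenol still acylated no phenoxide is present that could open the dioxane ring.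

Step 10
Reactants: 15 4-{(3R)-5-methoxy-3-methyl-7-[(E)-prop-1-enyl]-2,3-dihydro-1,4-benzodioxin-2-yl}-2,6-dimethoxyphenyl pivalate (both C2 epimers)
Product: 18 4-{(2R,3R)-5-methoxy-3-methyl-7-[(E)-prop-1-enyl]-2,3-dihydro-1,4-benzodioxin-2-yl}-2,6-dimethoxyphenol, via C2-epimeric phenols 16 (not isolated), via quinone methide 17 (not isolated)
Conditions: K2CO3 (30 mol %), MeOH, 50 °C; then aq. NH4Cl
Reagents that add atoms: none
Why: Base-catalysed methanolysis of the aryl pivalate frees the 4-hydroxyl group, whose phenoxide reversibly expels O1 from the benzylic C2 to give the para-quinone methide 17 and recloses by 6-exo-trig oxa-Michael addition, so that C2 should settle in the more stable trans (2R,3R) arrangement while C3, which is not part of the quinone methide system, keeps its configuration.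

**Compound list**

1 | 5-bromo-2-hydroxy-3-methoxybenzaldehyde | O=Cc1cc(Br)cc(OC)c1O | starting material
2 | 5-bromo-2-hydroxy-3-methoxyphenyl formate (not isolated) | O=COc1cc(Br)cc(OC)c1O | intermediate
3 | 5-bromo-3-methoxybenzene-1,2-diol | Oc1cc(Br)cc(OC)c1O | intermediate
4 | acetaldehyde dimethyl acetal (1,1-dimethoxyethane) | CC(OC)OC | starting material
5 | rac-6-bromo-4-methoxy-2-methyl-1,3-benzodioxole | CC1Oc2cc(Br)cc(OC)c2O1 | intermediate
6 | (4-hydroxy-3,5-dimethoxyphenyl)acetic acid | OC(=O)Cc1cc(OC)c(O)c(OC)c1 | starting material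
7 | methyl (4-hydroxy-3,5-dimethoxyphenyl)acetate | COC(=O)Cc1cc(OC)c(O)c(OC)c1 | intermediate
8 | methyl [3,5-dimethoxy-4-(pivaloyloxy)phenyl]acetate | COC(=O)Cc1cc(OC)c(OC(=O)C(C)(C)C)c(OC)c1 | intermediate
9 | methyl 2-diazo-2-[3,5-dimethoxy-4-(pivaloyloxy)phenyl]acetate | COC(=O)C(=[N+]=[N-])c1cc(OC)c(OC(=O)C(C)(C)C)c(OC)c1 | intermediate
10 | oxonium ylide at O1 of 5 carrying the aryl(methoxycarbonyl)methanide carbon, drawn without copper (not isolated) | CC1Oc2c(OC)cc(Br)cc2[O+]1[C-](C(=O)OC)c1cc(OC)c(OC(=O)C(C)(C)C)c(OC)c1 | intermediate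
11 | methyl (3R)-7-bromo-2-[3,5-dimethoxy-4-(pivaloyloxy)phenyl]-5-methoxy-3-methyl-2,3-dihydro-1,4-benzodioxine-2-carboxylate (both C2 epimers) | Brc1cc(OC)c2c(c1)OC(C(=O)OC)(c1cc(OC)c(OC(=O)C(C)(C)C)c(OC)c1)[C@@H](C)O2 | intermediate
12 | (3R)-7-bromo-2-[3,5-dimethoxy-4-(pivaloyloxy)phenyl]-5-methoxy-3-methyl-2,3-dihydro-1,4-benzodioxine-2-carboxylic acid (both C2 epimers) | Brc1cc(OC)c2c(c1)OC(C(=O)O)(c1cc(OC)c(OC(=O)C(C)(C)C)c(OC)c1)[C@@H](C)O2 | intermediate
13 | 4-[(3R)-7-bromo-5-methoxy-3-methyl-2,3-dihydro-1,4-benzodioxin-2-yl]-2,6-dimethoxyphenyl pivalate (both C2 epimers) | Brc1cc(OC)c2c(c1)OC(c1cc(OC)c(OC(=O)C(C)(C)C)c(OC)c1)[C@@H](C)O2 | intermediate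
14 | (E)-prop-1-enylboronic acid | C/C=C/B(O)O | starting material
15 | 4-{(3R)-5-methoxy-3-methyl-7-[(E)-prop-1-enyl]-2,3-dihydro-1,4-benzodioxin-2-yl}-2,6-dimethoxyphenyl pivalate (both C2 epimers) | C/C=C/c1cc(OC)c2c(c1)OC(c1cc(OC)c(OC(=O)C(C)(C)C)c(OC)c1)[C@@H](C)O2 | intermediate
16 | 4-{(3R)-5-methoxy-3-methyl-7-[(E)-prop-1-enyl]-2,3-dihydro-1,4-benzodioxin-2-yl}-2,6-dimethoxyphenol (both C2 epimers, not isolated) | C/C=C/c1cc(OC)c2c(c1)OC(c1cc(OC)c(O)c(OC)c1)[C@@H](C)O2 | intermediate
17 | 4-{(2R)-2-[2-hydroxy-6-methoxy-4-((E)-prop-1-enyl)phenoxy]propylidene}-2,6-dimethoxycyclohexa-2,5-dien-1-one (not isolated) | O=C1C(OC)=CC(=C[C@@H](C)Oc2c(OC)cc(/C=C/C)cc2O)C=C1OC | intermediate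
18 | 4-{(2R,3R)-5-methoxy-3-methyl-7-[(E)-prop-1-enyl]-2,3-dihydro-1,4-benzodioxin-2-yl}-2,6-dimethoxyphenol (CNP0227775.1) | C/C=C/c1cc(OC)c2c(c1)O[C@H](c1cc(OC)c(O)c(OC)c1)[C@@H](C)O2 | target

**Count**

Total: 10 steps. Longest linear sequence: 8 steps (6 to 18 through steps 3 to 10).

**Steps most likely to fail**

Step 6 (proposed new method). The carbene may be taken up by the methoxy-flanked acetal oxygen or inserted into the acetal C–H bond. The rearrangement may also leave the chiral copper centre or run with retention in a tight pair, so that C3 forms with low enantiomeric purity. The fallback uses known reactions only, sets out from 1 and comes back to the route at 18.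

Mitsunobu etherification of 1 with ethyl (S)-lactate (PPh3, DIAD, THF) should give, with inversion, ethyl (2R)-2-(4-bromo-2-formyl-6-methoxyphenoxy)propanoate F1. This fixes C3 from the chiral pool and places the lactate on the oxygen next to the methoxy group. Baeyer–Villiger oxidation (mCPBA, NaHCO3, CH2Cl2) would give ethyl (2R)-2-[4-bromo-2-(formyloxy)-6-methoxyphenoxy]propanoate F2. Methanolysis of the formate (Et3N, MeOH) gives ethyl (2R)-2-(4-bromo-2-hydroxy-6-methoxyphenoxy)propanoate F3, and acid-catalysed lactonisation (TsOH, toluene, 80 °C) gives (3R)-7-bromo-5-methoxy-3-methyl-2,3-dihydro-1,4-benzodioxin-2-one F4.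

Commercial 4-bromo-2,6-dimethoxyphenol is silylated (t-BuMe2SiCl, imidazole, DMF) to (4-bromo-2,6-dimethoxyphenoxy)(tert-butyl)dimethylsilane F5. Bromine–lithium exchange (n-BuLi, THF, −78 °C) gives [4-(tert-butyldimethylsilyloxy)-3,5-dimethoxyphenyl]lithium F6. Its addition to F4 at −78 °C gives the lactol (3R)-7-bromo-2-[4-(tert-butyldimethylsilyloxy)-3,5-dimethoxyphenyl]-5-methoxy-3-methyl-2,3-dihydro-1,4-benzodioxin-2-ol F7.

Ionic hydrogenation (Et3SiH, BF3·OEt2, CH2Cl2, −78 to −20 °C) through the 2-aryl oxocarbenium ion gives {4-[(3R)-7-bromo-5-methoxy-3-methyl-2,3-dihydro-1,4-benzodioxin-2-yl]-2,6-dimethoxyphenoxy}(tert-butyl)dimethylsilane F8 (C2 epimers). Suzuki coupling with 14 under the conditions of step 9 gives tert-butyl{2,6-dimethoxy-4-[(3R)-5-methoxy-3-methyl-7-[(E)-prop-1-enyl]-2,3-dihydro-1,4-benzodioxin-2-yl]phenoxy}dimethylsilane F9. Bu4NF in THF then frees the phenoxide of 16, which equilibrates C2 through 17 as in step 10 and should give 18.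

Step 8. Ring-opening beta-scission of the C3–O4 bond in the C2 radical may compete with hydrogen-atom transfer. The fallback sets out from 12 and comes back at 13; it ends the radical by oxidation instead of reduction. Anodic (Hofer–Moest) decarboxylation of 12 in methanol (graphite electrodes, Et3N (cat.), constant current) oxidises the radical at the electrode at once to the O1-stabilised benzylic cation, which the solvent traps. This should give the mixed ketal 4-[(3R)-7-bromo-2,5-dimethoxy-3-methyl-2,3-dihydro-1,4-benzodioxin-2-yl]-2,6-dimethoxyphenyl pivalate F10. Ionic hydrogenation (Et3SiH, BF3·OEt2, CH2Cl2, −40 °C) then gives 13.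

Step 10. Methanolysis of the hindered pivalate may be slow. The quinone methide may also be captured by methanol or drift towards its enol ether tautomer instead of reclosing, with loss of material and possible erosion at C3. The fallback sets out from 13 and comes back at 18. It separates deprotection from the adjustment of C2 and carries out the latter under acid before the acid-sensitive propenyl group is present.

Reductive removal of the pivalate (i-Bu2AlH, toluene, −78 °C) gives 4-[(3R)-7-bromo-5-methoxy-3-methyl-2,3-dihydro-1,4-benzodioxin-2-yl]-2,6-dimethoxyphenol F11 as the C2 epimers. CF3CO2H in CH2Cl2 (0 °C) reversibly ionises the benzylic C2–O1 bond, assisted by the para-hydroxyl group, and should leave the trans isomer 4-[(2R,3R)-7-bromo-5-methoxy-3-methyl-2,3-dihydro-1,4-benzodioxin-2-yl]-2,6-dimethoxyphenol F12. Stille coupling with (E)-tributyl(prop-1-enyl)stannane (Pd(PPh3)4, toluene, 90 °C) needs no base, so no phenoxide forms, and gives 18.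

**Further compounds**

F1 | step 6 | ethyl (2R)-2-(4-bromo-2-formyl-6-methoxyphenoxy)propanoate | CCOC(=O)[C@@H](C)Oc1c(C=O)cc(Br)cc1OC
F2 | step 6 | ethyl (2R)-2-[4-bromo-2-(formyloxy)-6-methoxyphenoxy]propanoate | CCOC(=O)[C@@H](C)Oc1c(OC=O)cc(Br)cc1OC
F3 | step 6 | ethyl (2R)-2-(4-bromo-2-hydroxy-6-methoxyphenoxy)propanoate | CCOC(=O)[C@@H](C)Oc1c(O)cc(Br)cc1OC
F4 | step 6 | (3R)-7-bromo-5-methoxy-3-methyl-2,3-dihydro-1,4-benzodioxin-2-one | Brc1cc(OC)c2c(c1)OC(=O)[C@@H](C)O2
F5 | step 6 | (4-bromo-2,6-dimethoxyphenoxy)(tert-butyl)dimethylsilane | COc1cc(Br)cc(OC)c1O[Si](C)(C)C(C)(C)C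
F6 | step 6 | [4-(tert-butyldimethylsilyloxy)-3,5-dimethoxyphenyl]lithium | [Li]c1cc(OC)c(O[Si](C)(C)C(C)(C)C)c(OC)c1
F7 | step 6 | (3R)-7-bromo-2-[4-(tert-butyldimethylsilyloxy)-3,5-dimethoxyphenyl]-5-methoxy-3-methyl-2,3-dihydro-1,4-benzodioxin-2-ol | Brc1cc(OC)c2c(c1)OC(O)(c1cc(OC)c(O[Si](C)(C)C(C)(C)C)c(OC)c1)[C@@H](C)O2
F8 | step 6 | {4-[(3R)-7-bromo-5-methoxy-3-methyl-2,3-dihydro-1,4-benzodioxin-2-yl]-2,6-dimethoxyphenoxy}(tert-butyl)dimethylsilane | Brc1cc(OC)c2c(c1)OC(c1cc(OC)c(O[Si](C)(C)C(C)(C)C)c(OC)c1)[C@@H](C)O2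
F9 | step 6 | tert-butyl{2,6-dimethoxy-4-[(3R)-5-methoxy-3-methyl-7-[(E)-prop-1-enyl]-2,3-dihydro-1,4-benzodioxin-2-yl]phenoxy}dimethylsilane | C/C=C/c1cc(OC)c2c(c1)OC(c1cc(OC)c(O[Si](C)(C)C(C)(C)C)c(OC)c1)[C@@H](C)O2
F10 | step 8 | 4-[(3R)-7-bromo-2,5-dimethoxy-3-methyl-2,3-dihydro-1,4-benzodioxin-2-yl]-2,6-dimethoxyphenyl pivalate | Brc1cc(OC)c2c(c1)OC(OC)(c1cc(OC)c(OC(=O)C(C)(C)C)c(OC)c1)[C@@H](C)O2
F11 | step 10 | 4-[(3R)-7-bromo-5-methoxy-3-methyl-2,3-dihydro-1,4-benzodioxin-2-yl]-2,6-dimethoxyphenol | Brc1cc(OC)c2c(c1)OC(c1cc(OC)c(O)c(OC)c1)[C@@H](C)O2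
F12 | step 10 | 4-[(2R,3R)-7-bromo-5-methoxy-3-methyl-2,3-dihydro-1,4-benzodioxin-2-yl]-2,6-dimethoxyphenol | Brc1cc(OC)c2c(c1)O[C@H](c1cc(OC)c(O)c(OC)c1)[C@@H](C)O2
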